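| setting | birch | cedar | oak | alder | Monday's | Saturday's | Friday's | Wednesday's |
|---|---|---|---|---|---|---|---|---|
| substrate | 20 mM | 20 mM | 20 mM | 20 mM | 5.0 mM | 30 mM | 10 mM | 20 mM |
| partner | 1.4 equiv | 3.7 equiv | 10 equiv | 2.5 equiv | 10.0 equiv | 1.20 equiv | 7.50 equiv | 2.50 equiv |
| initiator | 1 mol% | 1 mol% | 1 mol% | 0.68 mol% | 2 mol% | 0.25 mol% | 0.6 mol% | 1 mol% |
| remark | run made earlier | run made earlier | run made earlier | run made earlier |  |  |  |  |
| time |  |  |  |  | 2.5 min | 2.5 min | 2.5 min | 2.5 min |

| run | time / s | target / % | side product / % |
|---|---|---|---|
| birch | 10.0 | 11 | 6 |
| birch | 20.0 | 12 | 13 |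
| birch | 40.0 | 11 | 28 |
| birch | 50.0 | 11 | 28 |
| birch | 80.0 | 9 | 41 |
| cedar | 10.0 | 28 | 11 |
| cedar | 20.0 | 38 | 23 |
| cedar | 40.0 | 45 | 39 |
| cedar | 50.0 | 44 | 40 |
| cedar | 80.0 | 39 | 50 |
| oak | 10.0 | 79 | 13 |
| oak | 12.0 | 84 | 11 |
| oak | 20.0 | 90 | 14 |
| oak | 40.0 | 84 | 13 |
| oak | 80.0 | 86 | 13 |
| alder | 15.0 | 23 | 11 |
| alder | 30.0 | 20 | 26 |
| alder | 50.0 | 16 | 39 |
| alder | 60.0 | 15 | 41 |
| alder | 80.0 | 11 | 52 |

(standard deviation of a reading: 2 percentage points)

- a species is counted by the substrate in it: one side product counts as two

1. all flasks from highest to lowest share of target in all that became target or side product, at 2.5 min (Monday's / Saturday's / Friday's / Wednesday's)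
2. the share of target in all that became target or side product of the flask you put first, at 2.5 min
3. the share of target in all that became target or side product of the flask you put last, at 2.5 min

- The closed vessel starts with substrate, partner and a little initiator; reading side product as target plus substrate, the target ever made is the target standing plus half the side product.
- With the main step alone, substrate plus partner to target, the asked share is 100%.
- The second process is the stalling of that step: cedar's count of target made reads 64.0% at 50.0 s and 64.0% at 80.0 s.
- Scaling cedar's count with equivalents of partner and, if chains end in pairs, with the square root of the initiator concentration gives Monday's 1.22: this is the reach, the target that one burst can make per substrate charged.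
- The same scaling gives alder 0.357, and alder reads 0.355.
- Friday's gets 0.711, Wednesday's 0.432 and Saturday's 0.127, so my ranking runs down the reach .
- The third process is substrate attacking target. Alder's tail gives a reading of 1.64 /M/s.
- Monday's reach stands above one, so the side product is a correction. Cedar's first rate, scaled, clears Monday's substrate in 15.6 s. With substrate falling and target rising in straight lines, the side product is the constant times charged [substrate] times that time, over 3: 4.27%. My share for Monday's is therefore 95.7%.
- Each target made and then eaten takes two substrates, so my estimate for Saturday's is about 22.4 mM of [substrate] kept; target there then has a pseudo-first-order life of 27.2 s, and by this estimate 0.403% of it outlasts 2.5 min.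
- The forecast gives Monday's > Friday's > Wednesday's > Saturday's, with top 40% (28% to 55%) and low 3% (1% to 7%): “Dilution and high partner therefore favour target”.
- The flasks give Monday's > Friday's > Wednesday's > Saturday's, with top 94.1% and low 0.221%, against my 95.7% for Monday's.

    partner + first chain carrier → target + second chain carrier (k = 7000 /M/s)
    substrate + initiating radical → capped initiator + first chain carrier (k = 9.18 × 10⁵ /M/s)
    partner → decomposed reagent (k = 0.0332 /s)
    2 first chain carrier → ended chains (k = 3.50 × 10⁶ /M/s)
    substrate + second chain carrier → by-product + first chain carrier (k = 7350 /M/s)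
    substrate + target → side product (k = 1.88 /M/s)
    initiator → 2 initiating radical (k = 0.0750 /s)

- Monday's, with reach 1.22, holds substrate 0% and target 91.7% at 2.50 min, and target 91.7% at 25.0 min; ten times the time changes its share by nothing. Saturday's, with reach 0.127, has not come to rest: substrate 71.8% gives target a life of 24.7 s by the path from substrate + target alone, and target goes from 0.0610% to 0% at 25.0 min. Its share ends at 0%, while its side product stays 27.7%.
- The neighbour with 2.50 equiv of partner has a reach of 0.306. It computes to 32.9% of target made, with substrate 46.5% left and a share of 33.0%.

(Readings and results stem from a simulated flask for substances that don't exist.)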